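**Retrosynthetic overview**

1. The target is taken back, by loss of the protecting groups and a benzylic C–C coupling (C4–CH2Br plus an isobutenyl Grignard reagent, CH2Br from C4–CO2Me), to a methyl 7-siloxybenzofuran-4-carboxylate with the ring-A propyl chain at C5.
2. The strategy rests on the benzo ring of the benzofuran (C3a, C4, C5, C6, C7, C7a): oxygen at C7 para to the carbon substituent at C4, H at C6, linker at C5. C6 and C7–O are the enol ether of 2-acetylfuran; C4 and C5 are the sp carbons of an alkynoate whose ester carbon becomes the first prenyl carbon.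
3. Key disconnection: C6–C5 and C4–C3a, a Diels-Alder addition of 2-(1-siloxyvinyl)furan (diene = furan C2=C3 plus the siloxyvinyl group) to the ring-A hex-2-ynoate, followed by dehydrogenation.
4. The ynoate comes from a terminal alkyne and ClCO2Me; the alkyne from a Negishi coupling of the ring-A aryl bromide with a silylpentynylzinc reagent; the 1,1-dimethylallyl group from an aromatic Claisen rearrangement of a prenyl ether of 4-bromoresorcinol.
5. Ring order: ring A and the furan are bought; the benzo ring is the only ring built (step 10).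

Key step: step 10

Remark: the target is achiral; C6 of dienone 5 and C3a of cycloadduct 17 are transient racemic centres and need no control. Abbreviation used in the steps: ArA = 2,4-bis(methoxymethoxy)-5-(2-methylbut-3-en-2-yl)phenyl.

**Route**

Step 1
Reactants: 1 4-bromoresorcinol; 2 prenyl bromide (1-bromo-3-methylbut-2-ene)
Product: 3 2-bromo-5-[(3-methylbut-2-en-1-yl)oxy]phenol
Conditions: K2CO3 (1.0 equiv), 2 (1.0 equiv), acetone, rt
Reagents that add atoms: none
Why: Williamson ether synthesis; the hydroxyl para to bromine is the less hindered and more nucleophilic one (the ortho-bromo hydroxyl is hydrogen-bonded to Br and inductively deactivated), so mono-O-prenylation should occur mainly there, and the regioisomer and bis-ether are removed by chromatography.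

Step 2
Reactants: 3 2-bromo-5-[(3-methylbut-2-en-1-yl)oxy]phenol
Product: 4 1-bromo-2-(methoxymethoxy)-4-[(3-methylbut-2-en-1-yl)oxy]benzene
Conditions: MOMCl, i-Pr2NEt, CH2Cl2, 0 °C to rt
Reagents that add atoms: chloromethyl methyl ether (MOMCl), COCCl
Why: O-alkylation of the phenol with a chloromethyl ether (MOM acetal formation) under amine base, which leaves the allyl ether and the aryl bromide untouched.

Step 3
Reactants: 4 1-bromo-2-(methoxymethoxy)-4-[(3-methylbut-2-en-1-yl)oxy]benzene
Product: 6 4-bromo-5-(methoxymethoxy)-2-(2-methylbut-3-en-2-yl)phenol, via ortho-dienone 5 (not isolated)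
Conditions: PhNEt2, 185 °C, sealed tube, Ar
Reagents that add atoms: none
Why: Aromatic Claisen rearrangement, a [3,3] sigmatropic shift that inverts the prenyl unit into a 1,1-dimethylallyl group at the free ortho carbon; the other ortho carbon lies between two oxygens and is disfavoured sterically and by the meta donor, the para carbon is blocked by bromine, and dienone 5 tautomerises to the phenol.

Step 4
Reactants: 6 4-bromo-5-(methoxymethoxy)-2-(2-methylbut-3-en-2-yl)phenol
Product: 7 1-bromo-2,4-bis(methoxymethoxy)-5-(2-methylbut-3-en-2-yl)benzene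
Conditions: NaH, MOMCl, THF/DMF, 0 °C to rt
Reagents that add atoms: chloromethyl methyl ether (MOMCl), COCCl
Why: Williamson-type MOM ether formation; the sodium phenoxide is used because the hydroxyl is flanked by the tertiary alkyl group.

Step 5
Reactants: 8 (5-chloropent-1-yn-1-yl)trimethylsilane
Product: 9 (5-iodopent-1-yn-1-yl)trimethylsilane
Conditions: NaI, acetone, reflux
Reagents that add atoms: sodium iodide, [Na+].[I-]
Why: Finkelstein halide exchange on a primary chloride, driven by precipitation of NaCl.

Step 6
Reactants: 7 1-bromo-2,4-bis(methoxymethoxy)-5-(2-methylbut-3-en-2-yl)benzene; 9 (5-iodopent-1-yn-1-yl)trimethylsilane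
Product: 11 [5-(ArA)pent-1-yn-1-yl]trimethylsilane, via alkylzinc iodide 10 (not isolated)
Conditions: 9, Zn dust (activated by BrCH2CH2Br, Me3SiCl), THF, 40 °C; then 7, Pd(OAc)2 (2 mol%), SPhos (4 mol%), THF, 50 °C
Reagents that add atoms: none
Why: Negishi sp2–sp3 cross-coupling; zinc inserts into the primary iodide, and SPhos-ligated zerovalent palladium couples primary alkylzinc halides with electron-rich ortho-substituted aryl bromides, while the silyl group masks the alkyne and the ring-A alkene is meta to bromine and cannot undergo Heck cyclisation.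

Step 7
Reactants: 11 [5-(ArA)pent-1-yn-1-yl]trimethylsilane
Product: 12 1,5-bis(methoxymethoxy)-2-(2-methylbut-3-en-2-yl)-4-(pent-4-yn-1-yl)benzene
Conditions: K2CO3 (cat.), MeOH, rt
Reagents that add atoms: none
Why: Base-catalysed methanolysis of the C(sp)–Si bond (protodesilylation), to which MOM acetals are inert.

Step 8
Reactants: 12 1,5-bis(methoxymethoxy)-2-(2-methylbut-3-en-2-yl)-4-(pent-4-yn-1-yl)benzene
Product: 14 methyl 6-(ArA)hex-2-ynoate, via lithium acetylide 13 (not isolated)
Conditions: n-BuLi (1.05 equiv), THF, −78 °C; then added to ClCO2Me (excess), −78 to 0 °C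
Reagents that add atoms: methyl chloroformate, COC(=O)Cl
Why: Deprotonation of the terminal alkyne is far faster at −78 °C than ring lithiation between the MOM ethers, and acylation of the lithium acetylide with a chloroformate (alkoxycarbonylation) gives the ynoate; inverse addition limits a second acetylide addition.

Step 9
Reactants: 15 2-acetylfuran
Product: 16 2-[1-(tert-butyldimethylsilyloxy)vinyl]furan
Conditions: TBSOTf, Et3N, CH2Cl2, 0 °C
Reagents that add atoms: tert-butyldimethylsilyl trifluoromethanesulfonate (TBSOTf), CC(C)(C)[Si](C)(C)OS(=O)(=O)C(F)(F)F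
Why: Silyl enol ether formation by soft enolisation (silyl triflate and amine); the ketone has a single enolisable methyl group, so only one enol ether can form.

Step 10
Reactants: 14 methyl 6-(ArA)hex-2-ynoate; 16 2-[1-(tert-butyldimethylsilyloxy)vinyl]furan
Product: 18 methyl 7-(tert-butyldimethylsilyloxy)-5-[3-(ArA)propyl]-1-benzofuran-4-carboxylate, via 3a,6-dihydrobenzofuran cycloadduct 17 (not isolated)
Conditions: 16 (3 equiv), BHT (cat.), PhMe (1 M), 140 °C, sealed tube; volatiles removed; then DDQ (1.1 equiv), PhMe, 0 °C to rt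
Reagents that add atoms: none
Why: The siloxyvinyl group and the furan C2=C3 bond of 16 form an electron-rich 2-siloxy-1,3-diene with its largest HOMO coefficient on the terminal CH2, so a concerted but asynchronous [4+2] cycloaddition bonds this CH2 to the β-carbon of ynoate 14 and furan C3 to the ester-bearing α-carbon; the closest known reaction type is the extra-annular Diels-Alder reaction of 2-vinylfurans and their silyl enol ethers with acetylenic esters. The six-membered benzo ring is closed in the [4+2] cycloaddition mode, both σ bonds (C6–C5 and C4–C3a) forming in one event, which gives the 1,4-cyclohexadiene 17. DDQ then removes the hydrogens at C3a and C6 (hydride abstraction, then proton loss) and gives the aromatic benzofuran with the silyl ether kept at C7. No stereocentre remains, since C3a of 17 is racemic and becomes sp2 on aromatisation. The selectivity needed is regiochemical (chain at C5, ester at C4, para to the siloxy group) and is secured by the siloxy donor next to the CH2 terminus, which outweighs the weaker polarisation by the ring oxygen, together with the β-polarisation of the ynoate. Extra-annular addition is favoured over the reversible addition across the furan 2,5-positions, the ring-A alkene is unactivated and has no allylic hydrogen, prompt dehydrogenation forestalls loss of silanol, and excess diene, high concentration and 140 °C are planned because a β-alkyl ynoate is a sluggish dienophile.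

Step 11
Reactants: 18 methyl 7-(tert-butyldimethylsilyloxy)-5-[3-(ArA)propyl]-1-benzofuran-4-carboxylate
Product: 20 {7-(tert-butyldimethylsilyloxy)-5-[3-(ArA)propyl]-1-benzofuran-4-yl}methanol, via benzofuran-4-carbaldehyde 19 (not isolated)
Conditions: i-Bu2AlH (3 equiv), CH2Cl2, −78 to 0 °C; aq. potassium sodium tartrate
Reagents that add atoms: none
Why: Hydride reduction of the aryl ester to the primary alcohol through the aldehyde; aryl silyl ether, MOM acetals and the isolated alkene are inert to i-Bu2AlH.

Step 12
Reactants: 20 {7-(tert-butyldimethylsilyloxy)-5-[3-(ArA)propyl]-1-benzofuran-4-yl}methanol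
Product: 21 {[4-(bromomethyl)-5-[3-(ArA)propyl]-1-benzofuran-7-yl]oxy}(tert-butyl)dimethylsilane
Conditions: CBr4, PPh3, CH2Cl2, 0 °C; used crude
Reagents that add atoms: carbon tetrabromide, BrC(Br)(Br)Br
Why: Appel reaction; bromide displaces the alkoxyphosphonium group at the primary benzylic carbon under neutral conditions that preserve the MOM and silyl ethers.

Step 13
Reactants: 21 {[4-(bromomethyl)-5-[3-(ArA)propyl]-1-benzofuran-7-yl]oxy}(tert-butyl)dimethylsilane; 22 (2-methylprop-1-en-1-yl)magnesium bromide (commercial THF solution)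
Product: 23 tert-butyl{[5-[3-(ArA)propyl]-4-(3-methylbut-2-en-1-yl)-1-benzofuran-7-yl]oxy}dimethylsilane
Conditions: 22 (2 equiv), CuI (10 mol%), THF, −40 to 0 °C
Reagents that add atoms: none
Why: Copper-catalysed Kochi-type cross-coupling of a Grignard reagent with a benzylic bromide; the alkenylcuprate formed in the flask substitutes the bromide faster than the Grignard reagent attacks the aryl silyl ether, and the alkene needs no geometric control because its terminus carries two methyl groups.

Step 14
Reactants: 23 tert-butyl{[5-[3-(ArA)propyl]-4-(3-methylbut-2-en-1-yl)-1-benzofuran-7-yl]oxy}dimethylsilane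
Product: 24 5-[3-(ArA)propyl]-4-(3-methylbut-2-en-1-yl)-1-benzofuran-7-ol
Conditions: Bu4NF, AcOH, THF, 0 °C
Reagents that add atoms: none
Why: Fluoride-induced desilylation of the aryl silyl ether, driven by the Si–F bond; acetic acid buffers the electron-rich phenoxide, and MOM ethers are stable to fluoride.

Step 15
Reactants: 24 5-[3-(ArA)propyl]-4-(3-methylbut-2-en-1-yl)-1-benzofuran-7-ol
Product: 25 4-{3-[7-hydroxy-4-(3-methylbut-2-en-1-yl)-1-benzofuran-5-yl]propyl}-6-(2-methylbut-3-en-2-yl)benzene-1,3-diol
Conditions: aq. HCl (3 M)/MeOH (1:10), 40 °C, Ar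
Reagents that add atoms: none
Why: Acid-catalysed acetal exchange (MOM cleavage) in methanol; the mild acid and temperature are chosen so that neither the trisubstituted prenyl alkene nor the 1,1-dimethylallyl group ortho to a phenol is protonated.

**Compound list**

1 | 4-bromoresorcinol | Oc1ccc(Br)c(O)c1 | starting material
2 | prenyl bromide (1-bromo-3-methylbut-2-ene) | CC(C)=CCBr | starting material
3 | 2-bromo-5-[(3-methylbut-2-en-1-yl)oxy]phenol | Oc1cc(OCC=C(C)C)ccc1Br | intermediate
4 | 1-bromo-2-(methoxymethoxy)-4-[(3-methylbut-2-en-1-yl)oxy]benzene | COCOc1cc(OCC=C(C)C)ccc1Br | intermediate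
5 | 4-bromo-3-(methoxymethoxy)-6-(2-methylbut-3-en-2-yl)cyclohexa-2,4-dien-1-one (racemic, not isolated) | O=C1C=C(OCOC)C(Br)=CC1C(C)(C)C=C | intermediate
6 | 4-bromo-5-(methoxymethoxy)-2-(2-methylbut-3-en-2-yl)phenol | Oc1cc(OCOC)c(Br)cc1C(C)(C)C=C | intermediate
7 | 1-bromo-2,4-bis(methoxymethoxy)-5-(2-methylbut-3-en-2-yl)benzene | COCOc1cc(OCOC)c(Br)cc1C(C)(C)C=C | intermediate
8 | (5-chloropent-1-yn-1-yl)trimethylsilane | C[Si](C)(C)C#CCCCCl | starting material
9 | (5-iodopent-1-yn-1-yl)trimethylsilane | C[Si](C)(C)C#CCCCI | intermediate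
10 | [5-(trimethylsilyl)pent-4-yn-1-yl]zinc iodide (not isolated) | C[Si](C)(C)C#CCCC[Zn]I | intermediate
11 | {5-[2,4-bis(methoxymethoxy)-5-(2-methylbut-3-en-2-yl)phenyl]pent-1-yn-1-yl}trimethylsilane | C[Si](C)(C)C#CCCCc1cc(C(C)(C)C=C)c(OCOC)cc1OCOC | intermediate
12 | 1,5-bis(methoxymethoxy)-2-(2-methylbut-3-en-2-yl)-4-(pent-4-yn-1-yl)benzene | C#CCCCc1cc(C(C)(C)C=C)c(OCOC)cc1OCOC | intermediate
13 | {5-[2,4-bis(methoxymethoxy)-5-(2-methylbut-3-en-2-yl)phenyl]pent-1-yn-1-yl}lithium (not isolated) | [Li]C#CCCCc1cc(C(C)(C)C=C)c(OCOC)cc1OCOC | intermediate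
14 | methyl 6-[2,4-bis(methoxymethoxy)-5-(2-methylbut-3-en-2-yl)phenyl]hex-2-ynoate | COC(=O)C#CCCCc1cc(C(C)(C)C=C)c(OCOC)cc1OCOC | intermediate
15 | 2-acetylfuran | CC(=O)c1ccco1 | starting material
16 | 2-[1-(tert-butyldimethylsilyloxy)vinyl]furan | C=C(O[Si](C)(C)C(C)(C)C)c1ccco1 | intermediate
17 | methyl 7-(tert-butyldimethylsilyloxy)-5-{3-[2,4-bis(methoxymethoxy)-5-(2-methylbut-3-en-2-yl)phenyl]propyl}-3a,6-dihydro-1-benzofuran-4-carboxylate (racemic, not isolated) | COC(=O)C1=C(CCCc2cc(C(C)(C)C=C)c(OCOC)cc2OCOC)CC(O[Si](C)(C)C(C)(C)C)=C2OC=CC12 | intermediate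
18 | methyl 7-(tert-butyldimethylsilyloxy)-5-{3-[2,4-bis(methoxymethoxy)-5-(2-methylbut-3-en-2-yl)phenyl]propyl}-1-benzofuran-4-carboxylate | COC(=O)c1c(CCCc2cc(C(C)(C)C=C)c(OCOC)cc2OCOC)cc(O[Si](C)(C)C(C)(C)C)c2occc12 | intermediate
19 | 7-(tert-butyldimethylsilyloxy)-5-{3-[2,4-bis(methoxymethoxy)-5-(2-methylbut-3-en-2-yl)phenyl]propyl}-1-benzofuran-4-carbaldehyde (not isolated) | O=Cc1c(CCCc2cc(C(C)(C)C=C)c(OCOC)cc2OCOC)cc(O[Si](C)(C)C(C)(C)C)c2occc12 | intermediate
20 | {7-(tert-butyldimethylsilyloxy)-5-{3-[2,4-bis(methoxymethoxy)-5-(2-methylbut-3-en-2-yl)phenyl]propyl}-1-benzofuran-4-yl}methanol | OCc1c(CCCc2cc(C(C)(C)C=C)c(OCOC)cc2OCOC)cc(O[Si](C)(C)C(C)(C)C)c2occc12 | intermediate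
21 | {[4-(bromomethyl)-5-{3-[2,4-bis(methoxymethoxy)-5-(2-methylbut-3-en-2-yl)phenyl]propyl}-1-benzofuran-7-yl]oxy}(tert-butyl)dimethylsilane | BrCc1c(CCCc2cc(C(C)(C)C=C)c(OCOC)cc2OCOC)cc(O[Si](C)(C)C(C)(C)C)c2occc12 | intermediate
22 | (2-methylprop-1-en-1-yl)magnesium bromide | CC(C)=C[Mg]Br | starting material
23 | tert-butyl{[5-{3-[2,4-bis(methoxymethoxy)-5-(2-methylbut-3-en-2-yl)phenyl]propyl}-4-(3-methylbut-2-en-1-yl)-1-benzofuran-7-yl]oxy}dimethylsilane | CC(C)=CCc1c(CCCc2cc(C(C)(C)C=C)c(OCOC)cc2OCOC)cc(O[Si](C)(C)C(C)(C)C)c2occc12 | intermediate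
24 | 5-{3-[2,4-bis(methoxymethoxy)-5-(2-methylbut-3-en-2-yl)phenyl]propyl}-4-(3-methylbut-2-en-1-yl)-1-benzofuran-7-ol | CC(C)=CCc1c(CCCc2cc(C(C)(C)C=C)c(OCOC)cc2OCOC)cc(O)c2occc12 | intermediate
25 | 4-{3-[7-hydroxy-4-(3-methylbut-2-en-1-yl)-1-benzofuran-5-yl]propyl}-6-(2-methylbut-3-en-2-yl)benzene-1,3-diol | C=CC(C)(C)c1cc(CCCc2cc(O)c3occc3c2CC=C(C)C)c(O)cc1O | target

**Step count and risks**

Total step count: 15. Longest linear sequence: 13 steps (steps 1–4, 6–8 and 10–15, from 4-bromoresorcinol).

Steps most likely to fail:

1. Step 10. The cycloaddition may be too slow for a β-alkyl ynoate, so that the diene dimerises or loses its silyl group before it adds; the adduct may also lose silanol instead of being dehydrogenated, and DDQ could begin to attack the electron-rich ring-A benzylic position. Fallback with a stronger activating group on the dienophile: it sets out from alkyne 12, which is lithiated as in step 8 (acetylide 13) and formylated with DMF (quench into aq. KH2PO4) to give 6-[2,4-bis(methoxymethoxy)-5-(2-methylbut-3-en-2-yl)phenyl]hex-2-ynal F1. This alkynal is a far better dienophile and should add diene 16 at 60–80 °C in toluene with the same regiochemistry, giving the 7-(tert-butyldimethylsilyloxy)-3a,6-dihydro-1-benzofuran-4-carbaldehyde cycloadduct F2, which is dehydrogenated with DDQ in the same flask. The fallback comes back to the route at aldehyde 19, which is reduced to alcohol 20 with i-Bu2AlH as in step 11.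

2. Step 3. The [3,3] shift may go in part to the carbon between the two oxygens, and the 2-(1,1-dimethylallyl)phenol formed may rearrange further at 185 °C (abnormal Claisen rearrangement, cyclisation onto the hydroxyl). Fallback without a sigmatropic step, which also avoids the regiochemical question of step 1: it sets out from 1, which is converted with MOMCl (2.4 equiv) and i-Pr2NEt into 4-bromo-1,3-bis(methoxymethoxy)benzene F3. Bromination with NBS in MeCN at 0 °C, para to one MOM ether and ortho to the other, gives the symmetric 1,5-dibromo-2,4-bis(methoxymethoxy)benzene F4. A γ-selective palladium-catalysed Suzuki-Miyaura allylation of F4 (used in excess) with 3-methylbut-2-enylboronic acid pinacol ester (Pd(OAc)2, a bulky biaryl dialkylphosphine chosen for branched selectivity, K3PO4, THF/H2O) then places the 1,1-dimethylallyl group on one of the two equivalent carbons. The fallback comes back to the route at aryl bromide 7.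

3. Step 13. The labile benzylic bromide may undergo Wurtz-type homocoupling or ionise, and the Grignard reagent may attack the aryl silyl ether. Fallback that replaces the organomagnesium/copper substitution by a palladium cross-coupling with a neutral boron nucleophile: it sets out from bromide 21, which is coupled with 2-methylprop-1-enylboronic acid pinacol ester in a Suzuki-Miyaura reaction (PdCl2(dppf), K3PO4, THF/H2O, 60 °C), and comes back to the route at 23. Partial loss of the silyl group under the aqueous base would do no harm, because step 14 removes it.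

**Further compounds**

F1 | step 10 | 6-[2,4-bis(methoxymethoxy)-5-(2-methylbut-3-en-2-yl)phenyl]hex-2-ynal | O=CC#CCCCc1cc(C(C)(C)C=C)c(OCOC)cc1OCOC
F2 | step 10 | 7-(tert-butyldimethylsilyloxy)-5-{3-[2,4-bis(methoxymethoxy)-5-(2-methylbut-3-en-2-yl)phenyl]propyl}-3a,6-dihydro-1-benzofuran-4-carbaldehyde (racemic) | O=CC1=C(CCCc2cc(C(C)(C)C=C)c(OCOC)cc2OCOC)CC(O[Si](C)(C)C(C)(C)C)=C2OC=CC12
F3 | step 3 | 4-bromo-1,3-bis(methoxymethoxy)benzene | COCOc1ccc(Br)c(OCOC)c1
F4 | step 3 | 1,5-dibromo-2,4-bis(methoxymethoxy)benzene | COCOc1cc(OCOC)c(Br)cc1Br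
F0 | step 13 | none | none
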